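The constants give two speeds that matter: step one makes D.G on whatever Z exists, and step two makes that Z from L, which is the catalyst as charged.

    D + G + Z → D.G + Z, rate k1*[D]*[G]*[Z]/(1 + ([D]/sat1)) (sat1 = 0.36 M, k1 = 170 /M²/s, Ea1 = 44.0 kJ/mol)
    G + L → Z + X (k2 = 0.083 /M/s, Ea2 = 53.0 kJ/mol)
    (constants at 80 °C)

in all of them: D 0.80 M; G 0.720 M; L 1.9 mM; time 15 s
- maple: temperature 80 °C
- cedar: temperature 95 °C
- elm: temperature 65 °C
- larch: at 95 °C until 8.0 s, from then on at 65 °C

- all constants are for 80 °C and move with temperature by the activation energies

1. the flask that comes out highest in amount of D.G, in percent of the D charged, or "all alike" when all lie within 1.5 percentage points (maple / cedar / elm / larch / all alike)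
2. D.G at the end, in percent of the D charged, maple
3. D.G at the end, in percent of the D charged, cedar
4. D.G at the end, in percent of the D charged, elm
5. D.G at the end, in percent of the D charged, larch

Each flask starts without Z. With G held at its charge, L turns into Z pseudo-first-order, and x is the rate constant of step two times the G charged times the time, which in maple reaches 0.896. The Z curve is replaced by its mean: φ = 1 − (1 − e^(−x))/x, the mean share of the catalyst standing as Z, is 0.340 in maple. With L fully converted, D would fall at κ, the rate constant of step one times the G and L charged, divided by the saturation term at the D charged, so κ = 0.0722 /s. In maple, κφt = 0.368; this product Θ is the catalyst dose.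

Two extreme versions can then be solved. If G and the saturation term stood at their charged values, conversion would be 1 − e^(−Θ), or 30.8 % in maple. If G fell in step with D under the same saturation term, the rate would be second order in D and conversion Θ/(1 + Θ), or 26.9 % in maple. Maple should lie between them: its G does fall, but the second version holds the saturation term at 3.22, and with half the D left it is smaller, at 2.11. Both versions keep the Z curve reckoned with G at its charge, so they are estimates and not bounds.

From 80 °C to 95 °C, step one speeds up by a factor of 1.84 and step two by a factor of 2.09; at 65 °C they run at 0.514 and 0.449 of their speed at 80 °C. Cedar's dose is 1.09, giving 52.2 % to 66.4 %. Elm's is 0.0984, giving 8.96 % to 9.37 %.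

Larch adds two stages, with x reaching 0.997 hot and 0.188 cold, and the Z made hot stays. Its dose is 0.563, giving 36.0 % to 43.1 %. Cedar carries the largest dose, so this reckoning puts it highest.

The forecast named cedar, with 27.6 % for maple, 54.8 % for cedar, 9.1 % for elm and 37.5 % for larch, holding that “the product depends strongly on how much Z has formed”.

The simulation gives cedar as highest, with maple at 27.7 %, cedar at 54.9 %, elm at 9.05 % and larch at 37.6 %, each inside its bracket. A neighbour of larch, charged with 0.29 M of G, has a dose of 0.113, which gives 10.2 % to 10.7 %. That neighbour ends at 9.21 %, below its bracket, with a smaller share of its G left than of its D: 74 % of its G against 91 % of its D.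

The numbers of this flask were drawn at random within sensible limits; the result is computed.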